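Everything rests on cutting ring C of the flavanone across O1–C2 and C3–C4. The four atoms O1, C8a, C4a and C4 are read as a 4-methoxy ortho-quinone methide grown on the trioxygenated ring A, and C2–C3 as the vinyl group of a styrene that already carries ring B with its geranyl chain. A single chiral-acid-catalysed hetero-[4+2] then forges both bonds, closes ring C, sets C2 as S and leaves C4 as a methyl ether one oxidation level below the ketone. The partners are a MOM-protected phloroglucinaldehyde with one free phenol and a MOM-protected 3-geranyl-2,4-dioxygenated styrene.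

Key step: step 6

Assumption: the sense of induction of the chiral phosphoric acid in step 6 cannot be predicted with certainty; the route is written for the enantiomer of TRIP that delivers 2S. Geranyl stands for (2E)-3,7-dimethylocta-2,6-dien-1-yl throughout.

Step 1
Reactants: 1 2,4,6-trihydroxybenzaldehyde
Product: 2 2-hydroxy-4,6-bis(methoxymethoxy)benzaldehyde
Conditions: MOMCl (2.2 equiv), i-Pr2NEt (2.5 equiv), CH2Cl2, 0 °C
Reagents that add atoms: chloromethyl methyl ether, COCCl
Why: Williamson-type O-alkylation in which the 4-hydroxyl and one ortho hydroxyl react, while the last ortho hydroxyl, hydrogen-bonded to the aldehyde carbonyl, should stay free when the reagent is held near two equivalents.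

Step 2
Reactants: 3 resorcinol
Product: 4 1,3-bis(methoxymethoxy)benzene
Conditions: NaH (2.4 equiv), MOMCl (2.3 equiv), DMF, 0 °C to rt
Reagents that add atoms: chloromethyl methyl ether, COCCl
Why: Double Williamson etherification of the bis-phenoxide, which also installs the two directing groups for the metalations that follow.

Step 3
Reactants: 4 1,3-bis(methoxymethoxy)benzene; 5 geranyl bromide
Product: 8 2-geranyl-1,3-bis(methoxymethoxy)benzene, via aryllithium 6 (not isolated), via arylcopper 7 (not isolated)
Conditions: n-BuLi (1.1 equiv), THF, 0 °C to rt; CuI (1.0 equiv), −40 °C; 5 (1.1 equiv), −40 °C to rt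
Reagents that add atoms: none
Why: Directed ortho-metalation occurs at C2 between the two cooperating OMOM groups, and after transmetalation to copper the aryl group displaces bromide at the primary allylic carbon of 5 (SN2 allylic substitution), which should keep the E geometry of the chain.

Step 4
Reactants: 8 2-geranyl-1,3-bis(methoxymethoxy)benzene
Product: 10 3-geranyl-2,4-bis(methoxymethoxy)benzaldehyde, via aryllithium 9 (not isolated)
Conditions: n-BuLi (1.2 equiv), TMEDA (1.2 equiv), THF, −20 to 0 °C; DMF (2 equiv), −78 °C to rt; then H2O
Reagents that add atoms: N,N-dimethylformamide, CN(C)C=O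
Why: A second directed ortho-metalation at the only position still ortho to an OMOM group (C4, equivalent to C6), favoured over removal of a benzylic-allylic proton by coordination of the base to the acetal oxygens, is followed by formylation of the aryllithium with DMF (Bouveault-type formylation).

Step 5
Reactants: 10 3-geranyl-2,4-bis(methoxymethoxy)benzaldehyde
Product: 11 3-geranyl-2,4-bis(methoxymethoxy)styrene
Conditions: Ph3PCH3Br (1.3 equiv), KOtBu (1.25 equiv), THF, 0 °C; then 10, 0 °C to rt
Reagents that add atoms: methyltriphenylphosphonium bromide, C[P+](c1ccccc1)(c1ccccc1)c1ccccc1.[Br-]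
Why: Wittig methylenation of a non-enolisable aryl aldehyde with the unstabilised ylide, which leaves the MOM acetals and the chain alkenes alone.

Step 6
Reactants: 2 2-hydroxy-4,6-bis(methoxymethoxy)benzaldehyde; 11 3-geranyl-2,4-bis(methoxymethoxy)styrene
Product: 14 (2S,4S)-2-[3-geranyl-2,4-bis(methoxymethoxy)phenyl]-4-methoxy-5,7-bis(methoxymethoxy)chromane (2,4-cis), via dimethyl acetal 12 (not isolated), via ortho-quinone methide 13 (not isolated)
Conditions: 2 (1.3 equiv), 11 (1.0 equiv), HC(OMe)3 (2 equiv), TRIP (10 mol%, whichever enantiomer leads to 2S), 5 Å MS, toluene, −20 to 0 °C; Et3N quench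
Reagents that add atoms: trimethyl orthoformate, COC(OC)OC
Why: Proposed new method: the chiral acid converts 2 and HC(OMe)3 into acetal 12 and then, by loss of methanol, into the 4-methoxy ortho-quinone methide 13 (in protonated form an aryl oxocarbenium ion paired with the phosphate and hydrogen-bonded to it through the free ring A hydroxyl), and the terminal CH2 of styrene 11 attacks the methide carbon while the phenolic oxygen closes on the developing benzylic carbon in an asynchronous inverse-electron-demand hetero-Diels–Alder reaction. The closest known reaction type is the acid-catalysed [4+2] cycloaddition of ortho-quinone methides with styrenes to 2-arylchromans, which has chiral phosphoric acid versions for methides made from ortho-hydroxybenzyl alcohols. Ring C closes by this [4+2] cycloaddition, C3–C4 forming ahead of O1–C2, so that no chalcone and no separate cyclisation are involved. C2 is controlled by the catalyst, whose 3,3'-aryl groups shield one face of the bound methide–styrene pair, and C4 follows from the endo-type arrangement that places OMe and aryl cis, although C4 is erased in step 8. The step needs regioselectivity, secured by the polarisation of the partners (nucleophilic CH2 to the methide carbon, the cation-stabilising aryl-bearing carbon to oxygen), and chemoselectivity for the vinyl group over the two trisubstituted alkenes of the chain and over the MOM acetals, secured by the far higher nucleophilicity of the 2,4-dialkoxystyrene and the weakness of the acid. The three oxygens of ring A should make the ionisation easy at low temperature.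

Step 7
Reactants: 14 (2S,4S)-2-[3-geranyl-2,4-bis(methoxymethoxy)phenyl]-4-methoxy-5,7-bis(methoxymethoxy)chromane
Product: 15 (2S,4RS)-2-[3-geranyl-2,4-bis(methoxymethoxy)phenyl]-5,7-bis(methoxymethoxy)chroman-4-ol
Conditions: PPTS (0.2 equiv), THF/H2O (4:1), high dilution, rt
Reagents that add atoms: water, O
Why: SN1 solvolysis in which the C4–OMe bond ionises to a cation stabilised by O1 and the 5- and 7-oxygens and is captured by the large excess of water, the weak acid being expected to spare the MOM acetals, the chain alkenes and C2, so that a mixture of C4 epimers of intact 2S configuration should result.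

Step 8
Reactants: 15 (2S,4RS)-2-[3-geranyl-2,4-bis(methoxymethoxy)phenyl]-5,7-bis(methoxymethoxy)chroman-4-ol
Product: 16 (2S)-2-[3-geranyl-2,4-bis(methoxymethoxy)phenyl]-5,7-bis(methoxymethoxy)chroman-4-one
Conditions: Dess–Martin periodinane (1.3 equiv), pyridine (3 equiv), CH2Cl2, 0 °C to rt
Reagents that add atoms: none
Why: Dess–Martin oxidation of the secondary benzylic alcohol merges both C4 epimers into the ketone under buffered, non-basic conditions that should not trigger retro-oxa-Michael opening, so C2 should keep its S configuration.

Step 9
Reactants: 16 (2S)-2-[3-geranyl-2,4-bis(methoxymethoxy)phenyl]-5,7-bis(methoxymethoxy)chroman-4-one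
Product: 17 sanggenol A, (2S)-2-(3-geranyl-2,4-dihydroxyphenyl)-5,7-dihydroxychroman-4-one
Conditions: 3 M aq. HCl, MeOH, 40 °C, monitored and stopped at full conversion
Reagents that add atoms: none
Why: Acid-catalysed acetal methanolysis of the four MOM ethers frees the phenols, with dilute acid and mild temperature chosen so that cyclisation of the geranyl chain onto the flanking phenols and ring-opening at C2 should not compete.

Compound list
1 | 2,4,6-trihydroxybenzaldehyde | O=Cc1c(O)cc(O)cc1O | starting material
2 | 2-hydroxy-4,6-bis(methoxymethoxy)benzaldehyde | O=Cc1c(O)cc(OCOC)cc1OCOC | intermediate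
3 | resorcinol | Oc1cccc(O)c1 | starting material
4 | 1,3-bis(methoxymethoxy)benzene | COCOc1cccc(OCOC)c1 | intermediate
5 | geranyl bromide, (2E)-1-bromo-3,7-dimethylocta-2,6-diene | CC(C)=CCC/C(C)=C/CBr | starting material
6 | [2,6-bis(methoxymethoxy)phenyl]lithium (not isolated) | [Li]c1c(OCOC)cccc1OCOC | intermediate
7 | [2,6-bis(methoxymethoxy)phenyl]copper (not isolated) | [Cu]c1c(OCOC)cccc1OCOC | intermediate
8 | 2-geranyl-1,3-bis(methoxymethoxy)benzene | CC(C)=CCC/C(C)=C/Cc1c(OCOC)cccc1OCOC | intermediate
9 | [3-geranyl-2,4-bis(methoxymethoxy)phenyl]lithium (not isolated) | CC(C)=CCC/C(C)=C/Cc1c(OCOC)ccc([Li])c1OCOC | intermediate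
10 | 3-geranyl-2,4-bis(methoxymethoxy)benzaldehyde | CC(C)=CCC/C(C)=C/Cc1c(OCOC)ccc(C=O)c1OCOC | intermediate
11 | 3-geranyl-2,4-bis(methoxymethoxy)styrene | CC(C)=CCC/C(C)=C/Cc1c(OCOC)ccc(C=C)c1OCOC | intermediate
12 | 2-(dimethoxymethyl)-3,5-bis(methoxymethoxy)phenol (not isolated) | COC(OC)c1c(O)cc(OCOC)cc1OCOC | intermediate
13 | 6-(methoxymethylidene)-3,5-bis(methoxymethoxy)cyclohexa-2,4-dien-1-one (not isolated) | COC=C1C(=O)C=C(OCOC)C=C1OCOC | intermediate
14 | (2S,4S)-2-[3-geranyl-2,4-bis(methoxymethoxy)phenyl]-4-methoxy-5,7-bis(methoxymethoxy)chromane | CC(C)=CCC/C(C)=C/Cc1c(OCOC)ccc([C@@H]2C[C@H](OC)c3c(OCOC)cc(OCOC)cc3O2)c1OCOC | intermediate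
15 | (2S,4RS)-2-[3-geranyl-2,4-bis(methoxymethoxy)phenyl]-5,7-bis(methoxymethoxy)chroman-4-ol | CC(C)=CCC/C(C)=C/Cc1c(OCOC)ccc([C@@H]2CC(O)c3c(OCOC)cc(OCOC)cc3O2)c1OCOC | intermediate
16 | (2S)-2-[3-geranyl-2,4-bis(methoxymethoxy)phenyl]-5,7-bis(methoxymethoxy)chroman-4-one | CC(C)=CCC/C(C)=C/Cc1c(OCOC)ccc([C@@H]2CC(=O)c3c(OCOC)cc(OCOC)cc3O2)c1OCOC | intermediate
17 | sanggenol A, (2S)-2-(3-geranyl-2,4-dihydroxyphenyl)-5,7-dihydroxychroman-4-one | CC(C)=CCC/C(C)=C/Cc1c(O)ccc([C@@H]2CC(=O)c3c(O)cc(O)cc3O2)c1O | target

Total step count: 9. Longest linear sequence: 8 steps (steps 2 to 9, from resorcinol).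

Steps most likely to fail

Step 6 (Proposed new method). The strongly stabilised methoxy quinone methide may be too weak an electrophile for turnover under a weak acid. The bond to oxygen may also form outside the control of the catalyst, giving poor facial selectivity at C2, or the product may re-ionise at C4 and add a second styrene. The fallback uses known chemistry, sets out from 8 and comes back at 16. Compound 8 would be lithiated as in step 4, and the aryllithium 9 trapped with B(OMe)3 and hydrolysed to [3-geranyl-2,4-bis(methoxymethoxy)phenyl]boronic acid F1. Commercial 5,7-dihydroxychromone would be protected (NaH, MOMCl, DMF) as 5,7-bis(methoxymethoxy)-4H-chromen-4-one F2. A rhodium-catalysed asymmetric 1,4-addition of F1 to F2 (Hayashi–Miyaura reaction) is a known way from chromones to 2-arylchroman-4-ones. With [RhOH(cod)]2, a chiral biaryl bisphosphine of the enantiomer that gives 2S, aqueous KOH and toluene at 40 °C, it should give 16 directly. Steps 5 to 8 would then be unnecessary.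

Step 7. The C4 cation may lose a proton to the flav-3-ene or alkylate the electron-rich ring A of a second molecule. Ionisation of the C2–O1 bond, helped by the two oxygens of ring B, may erode the configuration at C2. The fallback sets out from 14 and comes back at 16. It replaces ionisation of the C–O bond by hydride abstraction: DDQ (1.2 equiv) in CH2Cl2/pH 7 buffer at 0 °C should remove the hydride at C4. That hydrogen is the most hydridic one, being benzylic to the trioxygenated ring and alpha to OMe. The resulting oxocarbenium ion would take up water and lose methanol to give the ketone. No new compound is made (F0), and step 8 falls away.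

Step 9. Protic acid may cyclise the geranyl chain onto the 2'- or 4'-phenol, add across a chain alkene, or open ring C at C2 with loss of configuration. The fallback sets out from 16 and comes back at 17. It replaces acetal hydrolysis by silyl transfer: TESOTf and 2,2'-bipyridyl in MeCN at 0 °C convert aryl MOM ethers into aryl triethylsilyl ethers without protic acid. This should give (2S)-2-[3-geranyl-2,4-bis(triethylsilyloxy)phenyl]-5,7-bis(triethylsilyloxy)chroman-4-one F3. The silyl ethers would then be cleaved with AcOH-buffered TBAF in THF at 0 °C to give 17.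

Further compounds
F1 | step 6 | [3-geranyl-2,4-bis(methoxymethoxy)phenyl]boronic acid | CC(C)=CCC/C(C)=C/Cc1c(OCOC)ccc(B(O)O)c1OCOC
F2 | step 6 | 5,7-bis(methoxymethoxy)-4H-chromen-4-one | O=c1ccoc2cc(OCOC)cc(OCOC)c12
F0 | step 7 | none | none
F3 | step 9 | (2S)-2-[3-geranyl-2,4-bis(triethylsilyloxy)phenyl]-5,7-bis(triethylsilyloxy)chroman-4-one | CC(C)=CCC/C(C)=C/Cc1c(O[Si](CC)(CC)CC)ccc([C@@H]2CC(=O)c3c(O[Si](CC)(CC)CC)cc(O[Si](CC)(CC)CC)cc3O2)c1O[Si](CC)(CC)CC
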